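**Retrosynthetic overview**

1. The target is read as a (3Z,6R)-α-alkylidene δ-lactone (O1, C2=O, C3, C4, C5, C6; C7 = C(CH3)2OH on C6) whose (4E,8E) chain ends in a 2-methyl-1,4-benzoquinone. The quinone is unmasked last from its dimethyl ether. The Z C3=C bond is cut by a Horner–Wadsworth–Emmons reaction in the Still–Gennari mode into aldehyde 11 (aryl bromide 3 + farnesyl bromide 4, terminal alkene cleaved) and phosphono lactone 21.
2. Enabling feature: C2(=O)–C3–C4–C5–C6(O) is a 1,5-dioxygenated chain with one more oxygen on C7. C2, C3, C6, C7 and the C7 oxygen can therefore be folded into the butenolide ring of 5,5-dimethyltetronic acid 13, where C3 and C6 are directly bonded as an enol double bond (C3=C6–OH) and the C7 oxygen acylates C2. C4–C5 is then ethylene.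
3. Key disconnection: C3–C4 and C5–C6 are both made by de Mayo photocycloaddition of ethylene to 13. The temporary C3–C6 bond is cleaved by retro-aldol, and the temporary C7–O–C2 lactone is later exchanged for the C6–O–C2 lactone.
4. Ring order: butenolide (five) → cyclobutane-fused bicycle (four/five) → oxepane-2,6-dione (seven) → δ-lactone (six, by translactonisation after Corey–Bakshi–Shibata reduction sets C6) → quinone ring (oxidation).

Key step: step 7

**Route**

Step 1
Reactants: 1 4-methoxy-2-methylphenol
Product: 2 2-bromo-4-methoxy-6-methylphenol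
Conditions: Br2 (1.0 equiv), CH2Cl2, −10 → 0 °C
Reagents that add atoms: bromine, BrBr
Why: Electrophilic aromatic bromination should go to the only free position ortho to the phenol OH, the strongest director, because the para position is blocked by OMe.

Step 2
Reactants: 2 2-bromo-4-methoxy-6-methylphenol
Product: 3 1-bromo-2,5-dimethoxy-3-methylbenzene
Conditions: MeI, K2CO3, acetone, reflux
Reagents that add atoms: iodomethane, CI
Why: Williamson O-methylation of the phenoxide masks the hydroquinone as the dimethyl ether that survives every later step and is the quinone precursor.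

Step 3
Reactants: 3 1-bromo-2,5-dimethoxy-3-methylbenzene, 4 (2E,6E)-farnesyl bromide
Product: 7 1,4-dimethoxy-2-methyl-6-[(2E,6E)-3,7,11-trimethyldodeca-2,6,10-trien-1-yl]benzene, via (2,5-dimethoxy-3-methylphenyl)lithium 5 (not isolated), via (2,5-dimethoxy-3-methylphenyl)copper 6 (not isolated)
Conditions: n-BuLi (1.05 equiv), THF, −78 °C; CuBr·SMe2 (1.0 equiv), −78 → −40 °C; then 4, −40 → 0 °C
Reagents that add atoms: none
Why: Bromine–lithium exchange, transmetalation to the arylcopper and SN2-type allylic substitution at the primary carbon of 4 should join the fragments with the 2E,6E geometry untouched.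

Step 4
Reactants: 7 1,4-dimethoxy-2-methyl-6-[(2E,6E)-3,7,11-trimethyldodeca-2,6,10-trien-1-yl]benzene
Product: 9 3-[(3E,7E)-9-(2,5-dimethoxy-3-methylphenyl)-3,7-dimethylnona-3,7-dien-1-yl]-2,2-dimethyloxirane, via terminal bromohydrin 8 (not isolated)
Conditions: NBS (1.1 equiv), THF/H2O (3:1), 0 °C; then K2CO3, MeOH, rt
Reagents that add atoms: water, O
Why: Bromohydrin formation in aqueous THF is selective for the terminal, most exposed trisubstituted alkene of a coiled polyprenyl chain, and base then closes the epoxide by intramolecular Williamson displacement (the new stereocentre is racemic and is erased in step 5).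

Step 5
Reactants: 9 3-[(3E,7E)-9-(2,5-dimethoxy-3-methylphenyl)-3,7-dimethylnona-3,7-dien-1-yl]-2,2-dimethyloxirane
Product: 11 (4E,8E)-10-(2,5-dimethoxy-3-methylphenyl)-4,8-dimethyldeca-4,8-dienal, via vicinal diol 10 (not isolated)
Conditions: HIO4·2H2O (1.2 equiv), THF/Et2O, 0 °C
Reagents that add atoms: none
Why: Acid-promoted epoxide hydration and periodate glycol cleavage (Malaprade reaction) should excise the terminal isopropylidene carbon as acetone and leave the aldehyde without touching the two E alkenes or the arene.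

Step 6
Reactants: 12 3-hydroxy-3-methylbutan-2-one
Product: 13 4-hydroxy-5,5-dimethylfuran-2(5H)-one (5,5-dimethyltetronic acid)
Conditions: (EtO)2CO (3 equiv), KOC(CH3)3 (2.2 equiv), THF, 0 °C → reflux; then aq. HCl
Reagents that add atoms: diethyl carbonate, CCOC(=O)OCC
Why: O-Ethoxycarbonylation of the tertiary alkoxide and Dieckmann-type intramolecular acylation of the methyl ketone enolate should give the fully enolised tetronic acid, whose stable anion drives the sequence.

Step 7
Reactants: 13 4-hydroxy-5,5-dimethylfuran-2(5H)-one, 14 ethylene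
Product: 16 7,7-dimethyloxepane-2,6-dione, via cis-fused cyclobutanol 15 (not isolated)
Conditions: hν (254 nm, low-pressure Hg lamps, quartz), ethylene sparge (large excess), MeCN (0.02 M), −30 °C; lamp off, then Et3N (0.2 equiv), −30 °C → rt
Reagents that add atoms: none
Why: De Mayo reaction: excitation of the enolised β-oxo-lactone chromophore of 13 (O=C2–C3=C6–OH inside the butenolide ring) and intersystem crossing give a triplet that adds to ethylene through a 1,4-biradical, so that C3–C4 and C5–C6 form in one photochemical operation to give cyclobutanol 15, and the amine then triggers a strain-driven retro-aldol cleavage of the temporary C3–C6 bond that expands the five-membered lactone to the seven-membered keto lactone 16. The closest known reaction types are the de Mayo reaction of enolised cyclic 1,3-diketones and the [2+2] photocycloaddition of tetronates and 1,3-dioxin-4-ones to alkenes followed by retro-aldol opening. The cyclobutane closes by stepwise [2+2] photocycloaddition (radical addition to ethylene, then recombination of the 1,4-biradical, cis fusion being the only one possible on a five-membered ring), whereas the seven-membered ring is not closed but released by fragmentation of the bicycle. No stereocentre has to be controlled, because ethylene is symmetric and both cyclobutane stereocentres are erased when C3 and C6 return to CH2 and C=O. The selectivity needed is cross-addition over photodimerisation of 13 and survival of the product ketone: the first is secured by dilution, excess ethylene and the ring-locked enol (no cis–trans decay channel), the second by the quaternary C7, which leaves retro-aldol as the only base pathway of 15, and by running that step with the lamp off so that 16 is never irradiated.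

Step 8
Reactants: 16 7,7-dimethyloxepane-2,6-dione
Product: 18 (6R)-6-(2-hydroxypropan-2-yl)oxan-2-one, via (6R)-6-hydroxy-7,7-dimethyloxepan-2-one 17 (not isolated)
Conditions: (S)-2-methyl-CBS-oxazaborolidine (10 mol %), BH3·SMe2 (0.7 equiv), THF, −30 °C; MeOH; then camphorsulfonic acid (10 mol %), CH2Cl2, rt
Reagents that add atoms: none
Why: Corey–Bakshi–Shibata reduction with the (S)-oxazaborolidine should deliver hydride to the ketone face that places the quaternary C7 in the large-group position and so set C6 as R, after which acid lets the new secondary hydroxyl take the acyl group from the hindered tertiary oxygen (seven- to six-membered translactonisation, no bond to C6 broken).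

Step 9
Reactants: 18 (6R)-6-(2-hydroxypropan-2-yl)oxan-2-one
Product: 19 (6R)-6-[2-(triethylsilyloxy)propan-2-yl]oxan-2-one
Conditions: Et3SiOTf (1.3 equiv), 2,6-lutidine, CH2Cl2, −78 → 0 °C
Reagents that add atoms: triethylsilyl trifluoromethanesulfonate, CC[Si](CC)(CC)OS(=O)(=O)C(F)(F)F
Why: Silyl triflate silylation masks the tertiary alcohol so that it can neither be phosphorylated nor attack the lactone under the strong bases of steps 10 and 11.

Step 10
Reactants: 19 (6R)-6-[2-(triethylsilyloxy)propan-2-yl]oxan-2-one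
Product: 21 (6R)-3-[bis(2,2,2-trifluoroethoxy)phosphoryl]-6-[2-(triethylsilyloxy)propan-2-yl]oxan-2-one, via ketene acetal phosphate 20 (not isolated)
Conditions: LiN(iPr)2 (1.1 equiv), THF, −78 °C; ClP(O)(OCH2CF3)2 (1.1 equiv); then LiN(iPr)2 (2.2 equiv), −78 → −20 °C; AcOH
Reagents that add atoms: bis(2,2,2-trifluoroethyl) phosphorochloridate, O=P(Cl)(OCC(F)(F)F)OCC(F)(F)F
Why: O-Phosphorylation of the lactone enolate followed by the amide-induced 1,3-phosphoryl shift from oxygen to carbon (vinyl phosphate to α-phosphono lactone rearrangement) is driven by the stabilised phosphonate anion, and the new C3 stereocentre is irrelevant because C3 becomes sp2 in step 11.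

Step 11
Reactants: 21 (6R)-3-[bis(2,2,2-trifluoroethoxy)phosphoryl]-6-[2-(triethylsilyloxy)propan-2-yl]oxan-2-one, 11 (4E,8E)-10-(2,5-dimethoxy-3-methylphenyl)-4,8-dimethyldeca-4,8-dienal
Product: 22 (3Z,6R)-3-[(4E,8E)-10-(2,5-dimethoxy-3-methylphenyl)-4,8-dimethyldeca-4,8-dien-1-ylidene]-6-[2-(triethylsilyloxy)propan-2-yl]oxan-2-one
Conditions: KN(SiMe3)2 (1.05 equiv), 18-crown-6 (4 equiv), THF, −78 °C; then 11, −78 °C; aq. NH4Cl at −78 °C
Reagents that add atoms: none
Why: Horner–Wadsworth–Emmons olefination in the Still–Gennari mode: with the electron-poor bis(trifluoroethyl) phosphonate and a crown-separated potassium ion the first adduct should eliminate faster than it equilibrates, giving the kinetic alkene with the chain cis to the lactone carbonyl (3Z).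

Step 12
Reactants: 22 (3Z,6R)-3-[(4E,8E)-10-(2,5-dimethoxy-3-methylphenyl)-4,8-dimethyldeca-4,8-dien-1-ylidene]-6-[2-(triethylsilyloxy)propan-2-yl]oxan-2-one
Product: 23 (3Z,6R)-3-[(4E,8E)-10-(2,5-dimethoxy-3-methylphenyl)-4,8-dimethyldeca-4,8-dien-1-ylidene]-6-(2-hydroxypropan-2-yl)oxan-2-one
Conditions: HF·pyridine, pyridine, THF, 0 °C → rt
Reagents that add atoms: none
Why: Buffered fluoride desilylation frees the tertiary alcohol without touching the alkylidene lactone, the alkenes or the aryl ethers.

Step 13
Reactants: 23 (3Z,6R)-3-[(4E,8E)-10-(2,5-dimethoxy-3-methylphenyl)-4,8-dimethyldeca-4,8-dien-1-ylidene]-6-(2-hydroxypropan-2-yl)oxan-2-one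
Product: 24 (3Z,6R)-3-[(4E,8E)-4,8-dimethyl-10-(5-methyl-3,6-dioxocyclohexa-1,4-dien-1-yl)deca-4,8-dien-1-ylidene]-6-(2-hydroxypropan-2-yl)oxan-2-one
Conditions: (NH4)2Ce(NO3)6 (2.5 equiv), MeCN/H2O (2:1), 0 °C, 20 min
Reagents that add atoms: water, O
Why: Oxidative demethylation of the 1,4-dimethoxyarene by tetravalent cerium (two one-electron oxidations, water adds to the arene radical cation, methanol leaves) should give the para-quinone at 0 °C faster than the isolated trisubstituted alkenes or the tertiary alcohol react.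

**Compound list**

1 | 4-methoxy-2-methylphenol | COc1ccc(O)c(C)c1 | starting material
2 | 2-bromo-4-methoxy-6-methylphenol | COc1cc(C)c(O)c(Br)c1 | intermediate
3 | 1-bromo-2,5-dimethoxy-3-methylbenzene | COc1cc(C)c(OC)c(Br)c1 | intermediate
4 | (2E,6E)-1-bromo-3,7,11-trimethyldodeca-2,6,10-triene ((2E,6E)-farnesyl bromide) | BrC/C=C(\C)CC/C=C(\C)CCC=C(C)C | starting material
5 | (2,5-dimethoxy-3-methylphenyl)lithium | [Li]c1cc(OC)cc(C)c1OC | intermediate
6 | (2,5-dimethoxy-3-methylphenyl)copper | [Cu]c1cc(OC)cc(C)c1OC | intermediate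
7 | 1,4-dimethoxy-2-methyl-6-[(2E,6E)-3,7,11-trimethyldodeca-2,6,10-trien-1-yl]benzene | COc1cc(C)c(OC)c(C/C=C(\C)CC/C=C(\C)CCC=C(C)C)c1 | intermediate
8 | (6E,10E)-3-bromo-12-(2,5-dimethoxy-3-methylphenyl)-2,6,10-trimethyldodeca-6,10-dien-2-ol (racemic) | COc1cc(C)c(OC)c(C/C=C(\C)CC/C=C(\C)CCC(Br)C(C)(C)O)c1 | intermediate
9 | 3-[(3E,7E)-9-(2,5-dimethoxy-3-methylphenyl)-3,7-dimethylnona-3,7-dien-1-yl]-2,2-dimethyloxirane (racemic) | COc1cc(C)c(OC)c(C/C=C(\C)CC/C=C(\C)CCC2OC2(C)C)c1 | intermediate
10 | (6E,10E)-12-(2,5-dimethoxy-3-methylphenyl)-2,6,10-trimethyldodeca-6,10-diene-2,3-diol (racemic) | COc1cc(C)c(OC)c(C/C=C(\C)CC/C=C(\C)CCC(O)C(C)(C)O)c1 | intermediate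
11 | (4E,8E)-10-(2,5-dimethoxy-3-methylphenyl)-4,8-dimethyldeca-4,8-dienal | COc1cc(C)c(OC)c(C/C=C(\C)CC/C=C(\C)CCC=O)c1 | intermediate
12 | 3-hydroxy-3-methylbutan-2-one | CC(=O)C(C)(C)O | starting material
13 | 4-hydroxy-5,5-dimethylfuran-2(5H)-one (5,5-dimethyltetronic acid) | O=C1C=C(O)C(C)(C)O1 | intermediate
14 | ethylene | C=C | starting material
15 | cis-5-hydroxy-4,4-dimethyl-3-oxabicyclo[3.2.0]heptan-2-one (racemic, one enantiomer drawn) | O=C1OC(C)(C)[C@]2(O)CC[C@H]12 | intermediate
16 | 7,7-dimethyloxepane-2,6-dione | O=C1CCCC(=O)C(C)(C)O1 | intermediate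
17 | (6R)-6-hydroxy-7,7-dimethyloxepan-2-one | O=C1CCC[C@@H](O)C(C)(C)O1 | intermediate
18 | (6R)-6-(2-hydroxypropan-2-yl)oxan-2-one | O=C1CCC[C@H](C(C)(C)O)O1 | intermediate
19 | (6R)-6-[2-(triethylsilyloxy)propan-2-yl]oxan-2-one | O=C1CCC[C@H](C(C)(C)O[Si](CC)(CC)CC)O1 | intermediate
20 | bis(2,2,2-trifluoroethyl) (6R)-6-[2-(triethylsilyloxy)propan-2-yl]-5,6-dihydro-4H-pyran-2-yl phosphate | O=P(OCC(F)(F)F)(OCC(F)(F)F)OC1=CCC[C@H](C(C)(C)O[Si](CC)(CC)CC)O1 | intermediate
21 | (6R)-3-[bis(2,2,2-trifluoroethoxy)phosphoryl]-6-[2-(triethylsilyloxy)propan-2-yl]oxan-2-one (both C3 epimers) | O=C1C(P(=O)(OCC(F)(F)F)OCC(F)(F)F)CC[C@H](C(C)(C)O[Si](CC)(CC)CC)O1 | intermediate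
22 | (3Z,6R)-3-[(4E,8E)-10-(2,5-dimethoxy-3-methylphenyl)-4,8-dimethyldeca-4,8-dien-1-ylidene]-6-[2-(triethylsilyloxy)propan-2-yl]oxan-2-one | COc1cc(C)c(OC)c(C/C=C(\C)CC/C=C(\C)CC/C=C2/CC[C@H](C(C)(C)O[Si](CC)(CC)CC)OC2=O)c1 | intermediate
23 | (3Z,6R)-3-[(4E,8E)-10-(2,5-dimethoxy-3-methylphenyl)-4,8-dimethyldeca-4,8-dien-1-ylidene]-6-(2-hydroxypropan-2-yl)oxan-2-one | COc1cc(C)c(OC)c(C/C=C(\C)CC/C=C(\C)CC/C=C2/CC[C@H](C(C)(C)O)OC2=O)c1 | intermediate
24 | (3Z,6R)-3-[(4E,8E)-4,8-dimethyl-10-(5-methyl-3,6-dioxocyclohexa-1,4-dien-1-yl)deca-4,8-dien-1-ylidene]-6-(2-hydroxypropan-2-yl)oxan-2-one | CC1=CC(=O)C=C(C/C=C(\C)CC/C=C(\C)CC/C=C2/CC[C@H](C(C)(C)O)OC2=O)C1=O | target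

**Step count and risks**

Total step count: 13. Longest linear sequence: 8 steps (12 → 24 through steps 6–13; the arene branch 1 → 24 through steps 1–5 and 11–13 is equally long).

Steps most likely to fail:

Step 7. Photodimerisation of 13, weak absorption at 254 nm, or light-induced α-cleavage of the ring-expanded ketone may erode the cycloaddition. The fallback avoids photochemistry and sets out from 12. Silylation (Et3SiOTf, 2,6-lutidine) would give 3-methyl-3-(triethylsilyloxy)butan-2-one F1, which can enolise only on the methyl side. Kinetic enolate allylation (LiN(iPr)2, THF, −78 °C; allyl bromide) would give 2-methyl-2-(triethylsilyloxy)hept-6-en-3-one F2. Corey–Bakshi–Shibata reduction with the (S)-oxazaborolidine would give (3R)-2-methyl-2-(triethylsilyloxy)hept-6-en-3-ol F3. Hydroboration–oxidation (9-BBN; NaOH, H2O2) would give (5R)-6-methyl-6-(triethylsilyloxy)heptane-1,5-diol F4. Oxidative lactonisation of this 1,5-diol (TEMPO, PhI(OAc)2) would deliver 19, where the fallback comes back to the route; steps 8 and 9 are then not needed.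

Step 10. The phosphoryl group may stay on oxygen, or the amide base may attack the electron-poor phosphate and displace trifluoroethoxide instead of inducing the 1,3-shift. The fallback sets out from 19 and makes the C–P bond directly with a trivalent phosphorus electrophile. The lithium enolate of 19 (LiN(iPr)2, THF, −78 °C) would be treated with ClP(OCH2CF3)2, which reacts at carbon, to give (6R)-3-[bis(2,2,2-trifluoroethoxy)phosphanyl]-6-[2-(triethylsilyloxy)propan-2-yl]oxan-2-one F5. Oxidation of the crude phosphonite (aqueous H2O2, 0 °C) would give 21, where it comes back.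

Step 11. Loss of kinetic control (reversible addition, warming before elimination) or base-induced equilibration through the dienolate may give the E alkylidene lactone, and the cyclic phosphonate anion may add sluggishly. The fallback moves the olefination to an open-chain ester, where the Still–Gennari olefination is best established, and sets out from 18. Acid-catalysed methanolysis with acetonide trapping (MeOH, 2,2-dimethoxypropane, camphorsulfonic acid) would give methyl 4-[(4R)-2,2,5,5-tetramethyl-1,3-dioxolan-4-yl]butanoate F6. Phosphorylation of its lithium enolate (LiN(iPr)2, 2.2 equiv; ClP(O)(OCH2CF3)2) would give methyl 2-[bis(2,2,2-trifluoroethoxy)phosphoryl]-4-[(4R)-2,2,5,5-tetramethyl-1,3-dioxolan-4-yl]butanoate F7. Olefination with 11 (KN(SiMe3)2, 18-crown-6, THF, −78 °C) would give methyl (2Z,6E,10E)-12-(2,5-dimethoxy-3-methylphenyl)-6,10-dimethyl-2-{2-[(4R)-2,2,5,5-tetramethyl-1,3-dioxolan-4-yl]ethyl}dodeca-2,6,10-trienoate F8. Aqueous acetic acid, then catalytic p-toluenesulfonic acid in toluene, would remove the acetonide and close the δ-lactone to give 23, where it comes back; step 12 is then not needed.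

**Further compounds**

F1 | step 7 | 3-methyl-3-(triethylsilyloxy)butan-2-one | CC(=O)C(C)(C)O[Si](CC)(CC)CC
F2 | step 7 | 2-methyl-2-(triethylsilyloxy)hept-6-en-3-one | C=CCCC(=O)C(C)(C)O[Si](CC)(CC)CC
F3 | step 7 | (3R)-2-methyl-2-(triethylsilyloxy)hept-6-en-3-ol | C=CCC[C@@H](O)C(C)(C)O[Si](CC)(CC)CC
F4 | step 7 | (5R)-6-methyl-6-(triethylsilyloxy)heptane-1,5-diol | OCCCC[C@@H](O)C(C)(C)O[Si](CC)(CC)CC
F5 | step 10 | (6R)-3-[bis(2,2,2-trifluoroethoxy)phosphanyl]-6-[2-(triethylsilyloxy)propan-2-yl]oxan-2-one | O=C1C(P(OCC(F)(F)F)OCC(F)(F)F)CC[C@H](C(C)(C)O[Si](CC)(CC)CC)O1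
F6 | step 11 | methyl 4-[(4R)-2,2,5,5-tetramethyl-1,3-dioxolan-4-yl]butanoate | COC(=O)CCC[C@H]1OC(C)(C)OC1(C)C
F7 | step 11 | methyl 2-[bis(2,2,2-trifluoroethoxy)phosphoryl]-4-[(4R)-2,2,5,5-tetramethyl-1,3-dioxolan-4-yl]butanoate | COC(=O)C(CC[C@H]1OC(C)(C)OC1(C)C)P(=O)(OCC(F)(F)F)OCC(F)(F)F
F8 | step 11 | methyl (2Z,6E,10E)-12-(2,5-dimethoxy-3-methylphenyl)-6,10-dimethyl-2-{2-[(4R)-2,2,5,5-tetramethyl-1,3-dioxolan-4-yl]ethyl}dodeca-2,6,10-trienoate | COC(=O)/C(CC[C@H]1OC(C)(C)OC1(C)C)=C\CC/C(C)=C/CC/C(C)=C/Cc1cc(OC)cc(C)c1OC
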